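**Plan**
- Retrosynthesis: the two acetates and the C6/C7 oxygens are traced back to a 6α-formyl labda-8,13-diene. Ring B, a cyclohexene with its alkene at C8=C9, is then cut at C5–C10 and C6–C7 as a Diels–Alder retron (diene C7=C8–C9=C10, dienophile C5=C6); because C1–C4 is the tether, this cut opens ring A as well.
- The acyclic trienal is cut at C5=C6 and C7=C8 (two Wittig reactions), C8–C17, C9–C11 (B-alkyl Suzuki–Miyaura coupling) and C1–C10 (carbocupration of ethyl but-2-ynoate).
- Forward: the C1–C5 chain is added to the ynoate and the adduct iodinated, the C11–C15 side chain is coupled on, the ester becomes the isopropenyl group and the acetal the (E)-enal. Rings A and B then form together in one step, followed by deformylation, C7 hydroxylation, C6 reduction, desilylation and acetylation.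
- Stereochemistry: the C9=C10 geometry comes from syn-carbocupration and retentive couplings, and 13Z from the starting enynol. C5 and C10 come from the catalyst-controlled endo cycloaddition, C7 from α-face hydroxylation of a dienolate, and C6 from α-face hydride delivery.

Key step: step 13

Assumption: labdane numbering (C1–C20) is used throughout, and the imidazolidinone is taken to shield the (E)-iminium ion in the usual sense (benzyl group over one face), so that the (2S,5S) salt leads to the 5S,10S series.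

**Route**

Step 1
Reactants: 1 isobutyronitrile; 2 1-bromo-3-chloropropane
Product: 4 5-chloro-2,2-dimethylpentanenitrile, via lithiated isobutyronitrile 3 (not isolated)
Conditions: LiN(iPr)2, THF, −78 °C; then 2, −78 °C → rt
Reagents that add atoms: none
Why: SN2 alkylation of the nitrile-stabilised tertiary carbanion at the bromide end of 2 (bromide leaves far faster than chloride) should build the quaternary C4 with its two methyl groups and keep the C1 chloride for later metalation.

Step 2
Reactants: 4 5-chloro-2,2-dimethylpentanenitrile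
Product: 5 5-chloro-2,2-dimethylpentanal
Conditions: iBu2AlH, CH2Cl2, −78 °C; then 1 M HCl, 0 °C
Reagents that add atoms: water, O
Why: Partial reduction of a nitrile with iBu2AlH stops at the aluminium aldimine, which aqueous acid should hydrolyse to the aldehyde (future C5) without touching the primary chloride.

Step 3
Reactants: 5 5-chloro-2,2-dimethylpentanal
Product: 6 5-chloro-1,1-dimethoxy-2,2-dimethylpentane
Conditions: HC(OMe)3, MeOH, TsOH·H2O (cat.), rt
Reagents that add atoms: trimethyl orthoformate, COC(OC)OC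
Why: Acid-catalysed acetalisation driven by the orthoformate should mask the aldehyde as a dimethyl acetal that tolerates the organomagnesium, organocopper and ylide chemistry ahead.

Step 4
Reactants: 6 5-chloro-1,1-dimethoxy-2,2-dimethylpentane; 7 ethyl but-2-ynoate
Product: 11 ethyl (2Z)-2-iodo-8,8-dimethoxy-3,7,7-trimethyloct-2-enoate, via alkylmagnesium chloride 8 (not isolated), via alkylcopper reagent 9 (not isolated), via alkenylcopper adduct 10 (not isolated)
Conditions: Mg, THF, reflux; CuBr·SMe2 (1 equiv), THF, −78 → −40 °C; 7, −78 °C; I2, THF, −78 → −20 °C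
Reagents that add atoms: iodine, II
Why: syn-Carbocupration of the ynoate by the Grignard-derived alkylcopper reagent delivers C1 to the β-carbon (C10) and copper to C9 on the same side, and iodinolysis of the carbon–copper bond with retention at low temperature should fix iodine cis to the C1 chain and the C10 methyl cis to the ester, which is the C9=C10 geometry the diene needs.

Step 5
Reactants: 12 (2Z)-3-methylpent-2-en-4-yn-1-ol
Product: 13 tert-butyl{[(2Z)-3-methylpent-2-en-4-yn-1-yl]oxy}diphenylsilane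
Conditions: tBuPh2SiCl, imidazole, DMF, 0 °C → rt
Reagents that add atoms: tert-butyl(chloro)diphenylsilane, CC(C)(C)[Si](Cl)(c1ccccc1)c1ccccc1
Why: Silylation of the primary allylic alcohol should protect the future C15 oxygen with a group that outlasts the organometallic steps, the mild acid of steps 11 and 13 and the bases of steps 10 and 15.

Step 6
Reactants: 13 silylated enynol
Product: 14 tert-butyl{[(2Z)-3-methylpenta-2,4-dien-1-yl]oxy}diphenylsilane
Conditions: H2 (1 atm), Pd/CaCO3 poisoned with Pb(OAc)2, quinoline, hexane, rt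
Reagents that add atoms: none
Why: Semihydrogenation over poisoned palladium should reduce the terminal alkyne to the vinyl group and stop there, leaving the (Z)-trisubstituted C13=C14 alkene unchanged.

Step 7
Reactants: 14 silylated (Z)-dienol; 11 (Z)-α-iodo enoate
Product: 16 ethyl (2E)-2-[(3Z)-5-{[tert-butyl(diphenyl)silyl]oxy}-3-methylpent-3-en-1-yl]-8,8-dimethoxy-3,7,7-trimethyloct-2-enoate, via B-alkyl-9-BBN 15 (not isolated)
Conditions: 9-BBN-H, THF, 0 °C → rt; then 11, Pd(dppf)Cl2 (5 mol %), AsPh3, Cs2CO3, DMF/THF/H2O, rt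
Reagents that add atoms: none
Why: 9-BBN-H adds only to the terminal carbon of the vinyl group (future C11), and B-alkyl Suzuki–Miyaura coupling of the resulting borane with the α-iodo enoate, which retains the alkene geometry, should join C11 to C9 cis to the C1 chain and complete the tetrasubstituted C9=C10 alkene.

Step 8
Reactants: 16 tetrasubstituted enoate
Product: 17 (2E)-2-[(3Z)-5-{[tert-butyl(diphenyl)silyl]oxy}-3-methylpent-3-en-1-yl]-N,8,8-trimethoxy-N,3,7,7-tetramethyloct-2-enamide
Conditions: MeNHOMe·HCl, iPrMgCl, THF, −20 °C → rt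
Reagents that add atoms: N,O-dimethylhydroxylamine hydrochloride, CNOC.Cl
Why: Aminolysis of the ester by the chloromagnesium amide of N,O-dimethylhydroxylamine (Weinreb amide formation) should proceed without Lewis acid, so the acetal and silyl ether stay intact.

Step 9
Reactants: 17 N-methoxy-N-methylamide
Product: 18 (3E)-3-[(3Z)-5-{[tert-butyl(diphenyl)silyl]oxy}-3-methylpent-3-en-1-yl]-9,9-dimethoxy-4,8,8-trimethylnon-3-en-2-one
Conditions: MeMgBr, THF, 0 °C; aq. NH4Cl
Reagents that add atoms: methylmagnesium bromide, C[Mg]Br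
Why: The chelated tetrahedral adduct of the Weinreb ketone synthesis resists a second addition, so the methyl ketone carrying C8 and C17 should result.

Step 10
Reactants: 18 methyl ketone
Product: 19 tert-butyl{[(2Z,6E)-12,12-dimethoxy-3,7,11,11-tetramethyl-6-(prop-1-en-2-yl)dodeca-2,6-dien-1-yl]oxy}diphenylsilane
Conditions: Ph3PCH3Br, KOtBu, toluene, rt → 80 °C
Reagents that add atoms: methyltriphenylphosphonium bromide, C[P+](c1ccccc1)(c1ccccc1)c1ccccc1.[Br-]
Why: Wittig methylenation of the acetyl group should install C7 and complete the C7=C8–C9=C10 diene without disturbing the defined C9=C10 geometry.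

Step 11
Reactants: 19 diene acetal
Product: 20 (6E,10Z)-12-{[tert-butyl(diphenyl)silyl]oxy}-2,2,6,10-tetramethyl-7-(prop-1-en-2-yl)dodeca-6,10-dienal
Conditions: pyridinium p-toluenesulfonate, acetone/H2O, 50 °C
Reagents that add atoms: water, O
Why: Mild acid-catalysed acetal hydrolysis should free the C5 aldehyde while the tert-butyldiphenylsilyl ether and the diene tolerate the weak acid.

Step 12
Reactants: 20 diene aldehyde
Product: 21 (2E,8E,12Z)-14-{[tert-butyl(diphenyl)silyl]oxy}-4,4,8,12-tetramethyl-9-(prop-1-en-2-yl)tetradeca-2,8,12-trienal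
Conditions: Ph3P=CHCHO (1.3 equiv), toluene, 80 °C
Reagents that add atoms: (triphenylphosphoranylidene)acetaldehyde, O=CC=P(c1ccccc1)(c1ccccc1)c1ccccc1
Why: The Wittig reaction of a stabilised formylmethylene ylide with the non-enolisable neopentyl aldehyde should give the (E)-enal (C5=C6 plus the formyl carbon) under the usual thermodynamic E preference.

Step 13
Reactants: 21 (2E,8E,12Z)-trienal
Product: 24 (5S,6S,10S)-15-{[tert-butyl(diphenyl)silyl]oxy}labda-8,13(Z)-diene-6-carbaldehyde (trans-fused; 6α-CHO; 5α-H; 10β-CH3), via trienal iminium ion 22 (not isolated), via cycloadduct iminium ion 23 (not isolated)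
Conditions: (2S,5S)-5-benzyl-2-tert-butyl-3-methylimidazolidin-4-one·CF3CO2H (20 mol %), MeCN/H2O (98:2), 0.05 M, −20 °C → rt
Reagents that add atoms: none
Why: Proposed new method: the amine salt should condense with enal 21 to the (E)-iminium ion 22, whose low-lying LUMO lets the tethered 1,1,2,3-tetrasubstituted diene add across C5=C6 in an asynchronous [4+2] event in which the C5–C10 bond runs ahead of the C6–C7 bond while the developing positive charge sits on the C7–C8–C9 allyl unit with its tertiary C9 end, after which the enamine carbon closes onto C7 and hydrolysis of 23 frees aldehyde 24 and the amine; the closest known reaction type is the imidazolidinone-catalysed type 1 intramolecular Diels–Alder reaction of (E,E)-2,7,9- and 2,8,10-trienals to trans-fused bicycles, which has not been shown with a fully substituted diene terminus or a neopentyl β-carbon. Ring B closes as the cyclohexene of the cycloaddition itself (C5–C10 and C6–C7), and ring A closes in the same event as the six-membered carbocycle completed by the C5–C10 bond across the four-carbon C1–C4 tether held in a chair-like array. C5 is set by the catalyst, whose benzyl group covers one face of 22 so that C10 reaches the Si face of the β-carbon; C10 is set relative to C5 by the (E)-C9=C10 geometry (tether outside, methyl inside) in the endo transition state, which places H-5 and the C10 methyl trans; C6 follows from the (E)-enal and suprafacial addition, which place the formyl group cis to H-5 (6α). The step needs face selectivity, endo over exo selectivity and ring closure in preference to proton loss from the allyl cation: the first rests on the catalyst, the second on the (E,E)-geometry with a four-carbon tether whose gem-dimethyl group at C4 favours the coiled chair-like conformer, and the third on the enamine carbon C6 being held next to C7 once C5–C10 has formed.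

Step 14
Reactants: 24 6α-formyl cycloadduct
Product: 26 (5S,10S)-15-{[tert-butyl(diphenyl)silyl]oxy}labda-8,13(Z)-dien-6-one, via piperidine enamine 25 (not isolated)
Conditions: piperidine, 4 Å molecular sieves, benzene, rt → 50 °C; then CuCl (10 mol %), O2 (1 atm), MeCN, rt
Reagents that add atoms: dioxygen, O=O
Why: The α-branched aldehyde should condense to the enamine, whose electron-rich C6=CH bond is cleaved by O2 under CuCl catalysis (oxidative deformylation via a dioxetane) to the C6 ketone and N-formylpiperidine, while the unactivated C8=C9 and C13=C14 alkenes are inert.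

Step 15
Reactants: 26 6-ketone
Product: 28 (5S,7S,10S)-15-{[tert-butyl(diphenyl)silyl]oxy}-7α-hydroxylabda-8,13(Z)-dien-6-one, via potassium dienolate 27 (not isolated)
Conditions: KN(SiMe3)2, THF, −78 °C; 2-(phenylsulfonyl)-3-phenyloxaziridine, −78 °C; aq. NH4Cl
Reagents that add atoms: 2-(phenylsulfonyl)-3-phenyloxaziridine, O=S(=O)(c1ccccc1)N1OC1c1ccccc1
Why: Deprotonation at the doubly activated C7 (α to the ketone and allylic) gives the dienolate, which should take up oxygen at its α-carbon (enolate hydroxylation with an N-sulfonyloxaziridine) along the pseudoaxial trajectory on the α-face, anti to the C10 methyl, to set 7α-OH.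

Step 16
Reactants: 28 7α-hydroxy-6-ketone
Product: 29 (5S,6S,7S,10S)-15-{[tert-butyl(diphenyl)silyl]oxy}labda-8,13(Z)-diene-6β,7α-diol
Conditions: NaBH4, MeOH/THF, −20 → 0 °C
Reagents that add atoms: none
Why: Hydride should reach the C6 carbonyl from the α-face because the β-face is blocked by the syn-axial C4β and C10 methyl groups, giving the axial 6β-alcohol (substrate-controlled ketone reduction).

Step 17
Reactants: 29 silylated 6β,7α-diol
Product: 30 labda-8,13(Z)-diene-6β,7α,15-triol
Conditions: Bu4NF, THF, 0 °C → rt; aq. NH4Cl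
Reagents that add atoms: none
Why: Fluoride-mediated cleavage of the silicon–oxygen bond should free the C15 hydroxyl without affecting the diol or the alkenes.

Step 18
Reactants: 30 triol
Product: 31 6β-hydroxylabda-8,13(Z)-diene-7α,15-diyl diacetate (CNP0415913.2)
Conditions: Ac2O (2.2 equiv), pyridine, DMAP (cat.), CH2Cl2, 0 °C
Reagents that add atoms: acetic anhydride, CC(=O)OC(C)=O
Why: Acylation should take place at the primary C15 hydroxyl and the allylic 7α-hydroxyl, while the 6β-hydroxyl, 1,3-diaxial to the C4β and C10 methyl groups, stays free (selective acetylation by steric differentiation).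

**Compound list**

1 | isobutyronitrile | CC(C)C#N | starting material
2 | 1-bromo-3-chloropropane | ClCCCBr | starting material
3 | lithiated isobutyronitrile (2-lithio-2-methylpropanenitrile) | [Li]C(C)(C)C#N | intermediate (not isolated)
4 | 5-chloro-2,2-dimethylpentanenitrile | N#CC(C)(C)CCCCl | intermediate
5 | 5-chloro-2,2-dimethylpentanal | O=CC(C)(C)CCCCl | intermediate
6 | 5-chloro-1,1-dimethoxy-2,2-dimethylpentane | COC(OC)C(C)(C)CCCCl | intermediate
7 | ethyl but-2-ynoate | CCOC(=O)C#CC | starting material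
8 | (5,5-dimethoxy-4,4-dimethylpentyl)magnesium chloride | COC(OC)C(C)(C)CCC[Mg]Cl | intermediate (not isolated)
9 | (5,5-dimethoxy-4,4-dimethylpentyl)copper, as its MgBrCl/SMe2 complex | COC(OC)C(C)(C)CCC[Cu] | intermediate (not isolated)
10 | ethyl 2-cuprio-8,8-dimethoxy-3,7,7-trimethyloct-2-enoate (copper cis to the C4 chain) | CCOC(=O)/C([Cu])=C(\C)CCCC(C)(C)C(OC)OC | intermediate (not isolated)
11 | ethyl (2Z)-2-iodo-8,8-dimethoxy-3,7,7-trimethyloct-2-enoate | CCOC(=O)/C(I)=C(\C)CCCC(C)(C)C(OC)OC | intermediate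
12 | (2Z)-3-methylpent-2-en-4-yn-1-ol | OC/C=C(/C)C#C | starting material
13 | tert-butyl{[(2Z)-3-methylpent-2-en-4-yn-1-yl]oxy}diphenylsilane | CC(C)(C)[Si](c1ccccc1)(c1ccccc1)OC/C=C(/C)C#C | intermediate
14 | tert-butyl{[(2Z)-3-methylpenta-2,4-dien-1-yl]oxy}diphenylsilane | CC(C)(C)[Si](c1ccccc1)(c1ccccc1)OC/C=C(/C)C=C | intermediate
15 | 9-[(3Z)-5-{[tert-butyl(diphenyl)silyl]oxy}-3-methylpent-3-en-1-yl]-9-borabicyclo[3.3.1]nonane | CC(C)(C)[Si](c1ccccc1)(c1ccccc1)OC/C=C(/C)CCB1C2CCCC1CCC2 | intermediate (not isolated)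
16 | ethyl (2E)-2-[(3Z)-5-{[tert-butyl(diphenyl)silyl]oxy}-3-methylpent-3-en-1-yl]-8,8-dimethoxy-3,7,7-trimethyloct-2-enoate | CCOC(=O)/C(CC/C(C)=C\CO[Si](c1ccccc1)(c1ccccc1)C(C)(C)C)=C(\C)CCCC(C)(C)C(OC)OC | intermediate
17 | (2E)-2-[(3Z)-5-{[tert-butyl(diphenyl)silyl]oxy}-3-methylpent-3-en-1-yl]-N,8,8-trimethoxy-N,3,7,7-tetramethyloct-2-enamide | CON(C)C(=O)/C(CC/C(C)=C\CO[Si](c1ccccc1)(c1ccccc1)C(C)(C)C)=C(\C)CCCC(C)(C)C(OC)OC | intermediate
18 | (3E)-3-[(3Z)-5-{[tert-butyl(diphenyl)silyl]oxy}-3-methylpent-3-en-1-yl]-9,9-dimethoxy-4,8,8-trimethylnon-3-en-2-one | CC(=O)/C(CC/C(C)=C\CO[Si](c1ccccc1)(c1ccccc1)C(C)(C)C)=C(\C)CCCC(C)(C)C(OC)OC | intermediate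
19 | tert-butyl{[(2Z,6E)-12,12-dimethoxy-3,7,11,11-tetramethyl-6-(prop-1-en-2-yl)dodeca-2,6-dien-1-yl]oxy}diphenylsilane | C=C(C)/C(CC/C(C)=C\CO[Si](c1ccccc1)(c1ccccc1)C(C)(C)C)=C(\C)CCCC(C)(C)C(OC)OC | intermediate
20 | (6E,10Z)-12-{[tert-butyl(diphenyl)silyl]oxy}-2,2,6,10-tetramethyl-7-(prop-1-en-2-yl)dodeca-6,10-dienal | C=C(C)/C(CC/C(C)=C\CO[Si](c1ccccc1)(c1ccccc1)C(C)(C)C)=C(\C)CCCC(C)(C)C=O | intermediate
21 | (2E,8E,12Z)-14-{[tert-butyl(diphenyl)silyl]oxy}-4,4,8,12-tetramethyl-9-(prop-1-en-2-yl)tetradeca-2,8,12-trienal | O=C/C=C/C(C)(C)CCC/C(C)=C(CC/C(C)=C\CO[Si](c1ccccc1)(c1ccccc1)C(C)(C)C)/C(C)=C | intermediate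
22 | (E)-iminium trifluoroacetate of 21 with (2S,5S)-5-benzyl-2-tert-butyl-3-methylimidazolidin-4-one | CN1[C@@H](C(C)(C)C)/[N+](=C/C=C/C(C)(C)CCC/C(C)=C(CC/C(C)=C\CO[Si](c2ccccc2)(c2ccccc2)C(C)(C)C)/C(C)=C)[C@@H](Cc2ccccc2)C1=O.[O-]C(=O)C(F)(F)F | intermediate (not isolated)
23 | iminium trifluoroacetate of cycloadduct 24 with the same imidazolidinone | CC(C)(C)[Si](c1ccccc1)(c1ccccc1)OC/C=C(/C)CCC1=C(C)C[C@H](/C=[N+]3\[C@@H](Cc4ccccc4)C(=O)N(C)[C@H]3C(C)(C)C)[C@H]2C(C)(C)CCC[C@]12C.[O-]C(=O)C(F)(F)F | intermediate (not isolated)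
24 | (5S,6S,10S)-15-{[tert-butyl(diphenyl)silyl]oxy}labda-8,13(Z)-diene-6-carbaldehyde (6α-CHO, 5α-H, 10β-CH3) | CC(C)(C)[Si](c1ccccc1)(c1ccccc1)OC/C=C(/C)CCC1=C(C)C[C@H](C=O)[C@H]2C(C)(C)CCC[C@]12C | intermediate
25 | piperidine enamine of 24 (6-(piperidin-1-ylmethylidene), enamine geometry not defined) | CC(C)(C)[Si](c1ccccc1)(c1ccccc1)OC/C=C(/C)CCC1=C(C)CC(=CN3CCCCC3)[C@H]2C(C)(C)CCC[C@]12C | intermediate (not isolated)
26 | (5S,10S)-15-{[tert-butyl(diphenyl)silyl]oxy}labda-8,13(Z)-dien-6-one | CC(C)(C)[Si](c1ccccc1)(c1ccccc1)OC/C=C(/C)CCC1=C(C)CC(=O)[C@H]2C(C)(C)CCC[C@]12C | intermediate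
27 | potassium 6,8-dien-6-olate of 26 | CC(C)(C)[Si](c1ccccc1)(c1ccccc1)OC/C=C(/C)CCC1=C(C)C=C([O-])[C@H]2C(C)(C)CCC[C@]12C.[K+] | intermediate (not isolated)
28 | (5S,7S,10S)-15-{[tert-butyl(diphenyl)silyl]oxy}-7α-hydroxylabda-8,13(Z)-dien-6-one | CC(C)(C)[Si](c1ccccc1)(c1ccccc1)OC/C=C(/C)CCC1=C(C)[C@H](O)C(=O)[C@H]2C(C)(C)CCC[C@]12C | intermediate
29 | (5S,6S,7S,10S)-15-{[tert-butyl(diphenyl)silyl]oxy}labda-8,13(Z)-diene-6β,7α-diol | CC(C)(C)[Si](c1ccccc1)(c1ccccc1)OC/C=C(/C)CCC1=C(C)[C@H](O)[C@@H](O)[C@H]2C(C)(C)CCC[C@]12C | intermediate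
30 | (5S,6S,7S,10S)-labda-8,13(Z)-diene-6β,7α,15-triol | OC/C=C(/C)CCC1=C(C)[C@H](O)[C@@H](O)[C@H]2C(C)(C)CCC[C@]12C | intermediate
31 | 6β-hydroxylabda-8,13(Z)-diene-7α,15-diyl diacetate (CNP0415913.2) | CC(=O)OC/C=C(/C)CCC1=C(C)[C@H](OC(C)=O)[C@@H](O)[C@H]2C(C)(C)CCC[C@]12C | target

**Step count and risks**

Total step count: 18. Longest linear sequence: 16 steps (steps 1–4 and 7–18, from isobutyronitrile); the side-chain branch (steps 5 and 6) joins at step 7.

Steps most likely to fail:

1. Step 13. Bond formation between the neopentyl β-carbon C5 and the fully substituted diene terminus C10 may be too slow for the iminium ion to be intercepted, so that the trienal is returned or the allyl cation loses a proton instead of closing ring B. Face and endo discrimination may also erode if higher temperature is needed. Fallback (auxiliary control, known chemistry, same two bonds): setting out from aldehyde 20, a Horner–Wadsworth–Emmons reaction with diethyl {2-[(4S)-4-benzyl-2-oxo-1,3-oxazolidin-3-yl]-2-oxoethyl}phosphonate (LiCl, iPr2NEt, MeCN) would give the (E)-trienimide F1. Me2AlCl in CH2Cl2 at −30 °C, chelating both carbonyl groups, would then drive the endo intramolecular Diels–Alder reaction on the face away from the benzyl group to the trans-fused 6α-acyl oxazolidinone F2. LiBH4 (THF, MeOH) would cleave the auxiliary to the 6α-hydroxymethyl compound F3, and Dess–Martin oxidation would return to aldehyde 24.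

2. Step 4. The alkenylcopper adduct may equilibrate through its allenoate form before iodine traps it, scrambling the C9=C10 geometry, or iodinolysis may be incomplete. Fallback (stereodefined enol triflate instead of carbometalation): setting out from borane 15 and alkylmagnesium chloride 8, oxidation of 15 (NaOH, H2O2) would give the homoallylic alcohol F4, and an Appel reaction (I2, PPh3, imidazole) the iodide F5. Formylation of 8 with DMF would give 6,6-dimethoxy-5,5-dimethylhexanal F6, and a Roskamp reaction (ethyl diazoacetate, SnCl2 cat.) the β-keto ester F7. C-Alkylation of F7 with F5 (NaH, DMF) would give the α-alkylated β-keto ester F8, and NaH followed by Tf2O would trap the chelated enolate as the (Z)-enol triflate F9. Stereoretentive Fe(acac)3-catalysed coupling with MeMgBr would then put the C10 methyl in place of the triflate and return to enoate 16.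

3. Step 15. Under the basic conditions the new α-ketol may isomerise by enediol shift into conjugation with C8=C9 or be oxidised further, and attack on the β-face may compete. Fallback (C7 oxygen introduced as a nucleophile): setting out from ketone 26 by way of dienolate 27, bromination with N-bromosuccinimide at −78 °C would give the 7α-bromo-6-ketone F10. NaBH4 would reduce it from the α-face to the trans-diaxial 7α-bromo-6β-ol F11, and K2CO3 in MeOH would close the 6β,7β-epoxide F12. Dilute aqueous HClO4 in THF would open the epoxide at the allylic C7 with inversion (trans-diaxial opening) and return to diol 29.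

Further compounds
F1 | step 13 | (4S)-4-benzyl-3-[(2E,8E,12Z)-14-{[tert-butyl(diphenyl)silyl]oxy}-4,4,8,12-tetramethyl-9-(prop-1-en-2-yl)tetradeca-2,8,12-trienoyl]-1,3-oxazolidin-2-one | O=C(/C=C/C(C)(C)CCC/C(C)=C(CC/C(C)=C\CO[Si](c1ccccc1)(c1ccccc1)C(C)(C)C)/C(C)=C)N1[C@@H](Cc2ccccc2)COC1=O
F2 | step 13 | (4S)-4-benzyl-3-{[(5S,6S,10S)-15-{[tert-butyl(diphenyl)silyl]oxy}labda-8,13(Z)-dien-6-yl]carbonyl}-1,3-oxazolidin-2-one | CC(C)(C)[Si](c1ccccc1)(c1ccccc1)OC/C=C(/C)CCC1=C(C)C[C@H](C(=O)N3[C@@H](Cc4ccccc4)COC3=O)[C@H]2C(C)(C)CCC[C@]12C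
F3 | step 13 | (5S,6S,10S)-15-{[tert-butyl(diphenyl)silyl]oxy}-6α-(hydroxymethyl)labda-8,13(Z)-diene | CC(C)(C)[Si](c1ccccc1)(c1ccccc1)OC/C=C(/C)CCC1=C(C)C[C@H](CO)[C@H]2C(C)(C)CCC[C@]12C
F4 | step 4 | (3Z)-5-{[tert-butyl(diphenyl)silyl]oxy}-3-methylpent-3-en-1-ol | CC(C)(C)[Si](c1ccccc1)(c1ccccc1)OC/C=C(/C)CCO
F5 | step 4 | tert-butyl{[(2Z)-5-iodo-3-methylpent-2-en-1-yl]oxy}diphenylsilane | CC(C)(C)[Si](c1ccccc1)(c1ccccc1)OC/C=C(/C)CCI
F6 | step 4 | 6,6-dimethoxy-5,5-dimethylhexanal | COC(OC)C(C)(C)CCCC=O
F7 | step 4 | ethyl 8,8-dimethoxy-7,7-dimethyl-3-oxooctanoate | CCOC(=O)CC(=O)CCCC(C)(C)C(OC)OC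
F8 | step 4 | ethyl 2-[(3Z)-5-{[tert-butyl(diphenyl)silyl]oxy}-3-methylpent-3-en-1-yl]-8,8-dimethoxy-7,7-dimethyl-3-oxooctanoate (racemic) | CCOC(=O)C(CC/C(C)=C\CO[Si](c1ccccc1)(c1ccccc1)C(C)(C)C)C(=O)CCCC(C)(C)C(OC)OC
F9 | step 4 | ethyl (2Z)-2-[(3Z)-5-{[tert-butyl(diphenyl)silyl]oxy}-3-methylpent-3-en-1-yl]-8,8-dimethoxy-7,7-dimethyl-3-{[(trifluoromethyl)sulfonyl]oxy}oct-2-enoate | CCOC(=O)/C(CC/C(C)=C\CO[Si](c1ccccc1)(c1ccccc1)C(C)(C)C)=C(\OS(=O)(=O)C(F)(F)F)CCCC(C)(C)C(OC)OC
F10 | step 15 | (5S,7S,10S)-7α-bromo-15-{[tert-butyl(diphenyl)silyl]oxy}labda-8,13(Z)-dien-6-one | CC(C)(C)[Si](c1ccccc1)(c1ccccc1)OC/C=C(/C)CCC1=C(C)[C@H](Br)C(=O)[C@H]2C(C)(C)CCC[C@]12C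
F11 | step 15 | 7α-bromo-15-{[tert-butyl(diphenyl)silyl]oxy}labda-8,13(Z)-dien-6β-ol | CC(C)(C)[Si](c1ccccc1)(c1ccccc1)OC/C=C(/C)CCC1=C(C)[C@H](Br)[C@@H](O)[C@H]2C(C)(C)CCC[C@]12C
F12 | step 15 | 15-{[tert-butyl(diphenyl)silyl]oxy}-6β,7β-epoxylabda-8,13(Z)-diene | CC(C)(C)[Si](c1ccccc1)(c1ccccc1)OC/C=C(/C)CCC1=C(C)[C@H]3O[C@H]3[C@H]2C(C)(C)CCC[C@]12C
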